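## Retrosynthetic overview

1. Ring B (the butenolide) is closed last by ring-closing metathesis of an acrylate ester that sits on a 2-methylene carbinol; global desilylation follows.
2. That acrylate comes from a Z-selective Wittig union of an α-silyloxy ketone with a γ-oxido ylide, acylated in the same flask; this sets the central Z trisubstituted alkene.
3. Ylide fragment: the butenolide carbinol C–O bond is set by Sharpless epoxidation of an E allylic alcohol, then the epoxide is isomerised to the 2-methylene carbinol.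
4. Ketone fragment: the E alkene comes from alkyne carboalumination and conjugate addition to a four-carbon vinyl ketone; the ring carbinol C–O bond is installed first, directly on dihydro-β-ionone, by a new enantioselective allylic C–H oxygenation (key step).
5. Ring order: ring A (cyclohexene) is bought in with dihydro-β-ionone; ring B is formed in the penultimate step.

Assumption: in the new step the (S,S)-ligand is taken to give the (S)-ester (its antipode is used if the sense is the reverse); racemic 7 and 8 are used as such because their carbinol centre is oxidised away.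

## Route

Step 1
Reactants: 1 dihydro-β-ionone, 4-(2,6,6-trimethylcyclohex-1-en-1-yl)butan-2-one
Product: 3 4-[(3S)-3-hydroxy-2,6,6-trimethylcyclohex-1-en-1-yl]butan-2-one, via 4-nitrobenzoate ester 2 (not isolated)
Conditions: Cu(MeCN)4PF6 (5 mol%), (S,S)-2,2′-isopropylidenebis(4-tert-butyl-2-oxazoline) (6 mol%), N-fluorobenzenesulfonimide (1.5 equiv), 4-nitrobenzoic acid (2 equiv), Li2CO3 (1 equiv), PhCl, 0 °C; filter through basic alumina; K2CO3 (cat.), MeOH, rt
Reagents that add atoms: 4-nitrobenzoic acid, OC(=O)c1ccc(cc1)[N+](=O)[O-]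
Why: Proposed new method: the bisoxazoline-ligated Cu(MeCN)4PF6 catalyst reduces N-fluorobenzenesulfonimide to a sulfonimidyl radical held on divalent copper, a bulky electrophilic hydrogen-atom abstractor that should take the most accessible and most electron-rich allylic hydrogen (the ring CH2 next to the methyl-bearing alkene carbon) rather than the methyl group, the neopentyl-like side-chain CH2 or the positions deactivated by the ketone; the allyl radical is then captured at copper bearing the 4-nitrobenzoate ligand, C–O reductive elimination from trivalent copper at the less hindered allyl terminus sets the (S) carbinol centre, and methanolysis frees the alcohol, the closest known reactions being the bisoxazoline–copper Kharasch–Sosnovsky allylic acyloxylation of cycloalkenes and copper/N-fluorobenzenesulfonimide radical-relay C–H cyanation and etherification.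

Step 2
Reactants: 3 4-[(3S)-3-hydroxy-2,6,6-trimethylcyclohex-1-en-1-yl]butan-2-one
Product: 4 4-[(3S)-3-(tert-butyldimethylsilyloxy)-2,6,6-trimethylcyclohex-1-en-1-yl]butan-2-one
Conditions: TBSCl, imidazole, DMF, rt
Reagents that add atoms: tert-butyldimethylsilyl chloride (TBSCl), CC(C)(C)[Si](C)(C)Cl
Why: Silyl ether formation on the secondary allylic alcohol is routine, leaves the ketone alone and does not touch the stereocentre.

Step 3
Reactants: 4 4-[(3S)-3-(tert-butyldimethylsilyloxy)-2,6,6-trimethylcyclohex-1-en-1-yl]butan-2-one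
Product: 6 tert-butyl{[(1S)-3-(but-3-yn-1-yl)-2,4,4-trimethylcyclohex-2-en-1-yl]oxy}dimethylsilane, via enol phosphate 5 (not isolated)
Conditions: LiN(iPr)2 (1.1 equiv), THF, −78 °C; ClP(O)(OEt)2; LiN(iPr)2 (2.3 equiv), −78 °C → rt; H2O
Reagents that add atoms: none
Why: Kinetic deprotonation at the methyl group, O-phosphorylation and amide-induced elimination of the enol phosphate (Negishi conversion of a methyl ketone into a terminal alkyne) give the alkyne, the silyl ether being inert to the base.

Step 4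
Reactants: 7 but-3-ene-1,2-diol (racemic)
Product: 8 1-(tert-butyldimethylsilyloxy)but-3-en-2-ol (racemic)
Conditions: TBSCl (1.0 equiv), imidazole, CH2Cl2, −20 → 0 °C
Reagents that add atoms: tert-butyldimethylsilyl chloride (TBSCl), CC(C)(C)[Si](C)(C)Cl
Why: The primary hydroxyl is silylated much faster than the secondary allylic one (selective silyl ether formation).

Step 5
Reactants: 8 1-(tert-butyldimethylsilyloxy)but-3-en-2-ol
Product: 9 1-(tert-butyldimethylsilyloxy)but-3-en-2-one
Conditions: Dess–Martin periodinane, CH2Cl2, 0 °C; used at once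
Reagents that add atoms: none
Why: Dess–Martin oxidation converts the secondary allylic alcohol into the vinyl ketone under neutral conditions that avoid conjugate addition and polymerisation.

Step 6
Reactants: 6 tert-butyl{[(1S)-3-(but-3-yn-1-yl)-2,4,4-trimethylcyclohex-2-en-1-yl]oxy}dimethylsilane; 9 1-(tert-butyldimethylsilyloxy)but-3-en-2-one
Product: 10 (5E)-1-(tert-butyldimethylsilyloxy)-8-[(3S)-3-(tert-butyldimethylsilyloxy)-2,6,6-trimethylcyclohex-1-en-1-yl]-6-methyloct-5-en-2-one
Conditions: Me3Al (2 equiv), Cp2ZrCl2 (25 mol%), CH2Cl2, 0 °C → rt; volatiles off; THF, CuBr·SMe2 (10 mol%), 9, −30 °C; aq. NH4Cl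
Reagents that add atoms: trimethylaluminium, C[Al](C)C
Why: Negishi Cp2ZrCl2-catalysed carboalumination adds methyl and aluminium syn across the terminal alkyne and so fixes the E trisubstituted alkene, and CuBr·SMe2-catalysed conjugate addition of the alkenylalane to the unhindered enone forms the C–C bond with retention of alkene geometry.

Step 7
Reactants: 11 5-bromo-2-methylpent-2-ene
Product: 12 (2E)-5-bromo-2-methylpent-2-en-1-ol
Conditions: SeO2 (20 mol%), t-BuOOH (3 equiv), salicylic acid (10 mol%), CH2Cl2, rt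
Reagents that add atoms: tert-butyl hydroperoxide, CC(C)(C)OO
Why: SeO2 allylic oxidation (ene reaction then [2,3]-sigmatropic shift) hydroxylates the E methyl group of the trisubstituted alkene selectively.

Step 8
Reactants: 12 (2E)-5-bromo-2-methylpent-2-en-1-ol
Product: 13 [(2S,3S)-3-(2-bromoethyl)-2-methyloxiran-2-yl]methanol
Conditions: Ti(OiPr)4 (10 mol%), L-(+)-diethyl tartrate (12 mol%), t-BuOOH, 4 Å MS, CH2Cl2, −20 °C
Reagents that add atoms: tert-butyl hydroperoxide, CC(C)(C)OO
Why: Sharpless asymmetric epoxidation with the Ti(OiPr)4/L-(+)-diethyl tartrate catalyst delivers oxygen to one face of the E allylic alcohol and so forms the C–O bond of the later butenolide carbinol carbon as the (S) centre, the remote bromide being inert.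

Step 9
Reactants: 13 [(2S,3S)-3-(2-bromoethyl)-2-methyloxiran-2-yl]methanol
Product: 14 tert-butyl{[(2S,3S)-3-(2-bromoethyl)-2-methyloxiran-2-yl]methoxy}dimethylsilane
Conditions: TBSCl, imidazole, DMF, 0 °C → rt
Reagents that add atoms: tert-butyldimethylsilyl chloride (TBSCl), CC(C)(C)[Si](C)(C)Cl
Why: Silyl ether formation on the primary alcohol is routine and blocks the oxygen that would otherwise be lost in the next step.

Step 10
Reactants: 14 tert-butyl{[(2S,3S)-3-(2-bromoethyl)-2-methyloxiran-2-yl]methoxy}dimethylsilane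
Product: 15 (3S)-5-bromo-2-[(tert-butyldimethylsilyloxy)methyl]pent-1-en-3-ol
Conditions: Cp2TiCl2 (2.2 equiv), Mn, THF, rt; dil. HCl
Reagents that add atoms: none
Why: Cp2TiCl (trivalent titanium) opens the epoxide by single-electron transfer at the tertiary carbon and a second Cp2TiCl takes a hydrogen atom from the unhindered methyl group (radical epoxide-to-allylic-alcohol isomerisation), so the secondary C–O bond and its (S) configuration are untouched.

Step 11
Reactants: 15 (3S)-5-bromo-2-[(tert-butyldimethylsilyloxy)methyl]pent-1-en-3-ol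
Product: 16 {(3S)-4-[(tert-butyldimethylsilyloxy)methyl]-3-hydroxypent-4-en-1-yl}triphenylphosphonium bromide
Conditions: PPh3, MeCN, 80 °C
Reagents that add atoms: triphenylphosphine, c1ccc(cc1)P(c1ccccc1)c1ccccc1
Why: SN2 quaternisation of triphenylphosphine by the primary bromide (phosphonium salt formation) is neutral and leaves the allylic alcohol and silyl ether alone.

Step 12
Reactants: 16 {(3S)-4-[(tert-butyldimethylsilyloxy)methyl]-3-hydroxypent-4-en-1-yl}triphenylphosphonium bromide; 10 (5E)-1-(tert-butyldimethylsilyloxy)-8-[(3S)-3-(tert-butyldimethylsilyloxy)-2,6,6-trimethylcyclohex-1-en-1-yl]-6-methyloct-5-en-2-one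
Product: 18 (3S,5Z,9E)-2,6-bis[(tert-butyldimethylsilyloxy)methyl]-12-[(3S)-3-(tert-butyldimethylsilyloxy)-2,6,6-trimethylcyclohex-1-en-1-yl]-10-methyldodeca-1,5,9-trien-3-yl prop-2-enoate, via Wittig alcohol 17 (not isolated)
Conditions: KN(SiMe3)2 (2 equiv per 16), THF, −78 → 0 °C; 10, −78 → 0 °C; acryloyl chloride, −78 → 0 °C
Reagents that add atoms: acryloyl chloride, C=CC(=O)Cl
Why: The γ-oxido ylide adds to the α-silyloxy ketone in a salt-free Wittig reaction which, as is general for α-alkoxy ketones and unstabilised ylides, places the CH2OTBS group cis to the new alkyl substituent (Z alkene), and the potassium alkoxide left behind is acylated in the same flask without touching the carbinol centre.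

Step 13
Reactants: 18 (3S,5Z,9E)-2,6-bis[(tert-butyldimethylsilyloxy)methyl]-12-[(3S)-3-(tert-butyldimethylsilyloxy)-2,6,6-trimethylcyclohex-1-en-1-yl]-10-methyldodeca-1,5,9-trien-3-yl prop-2-enoate
Product: 19 (5S)-4-[(tert-butyldimethylsilyloxy)methyl]-5-{(2Z,6E)-3-[(tert-butyldimethylsilyloxy)methyl]-9-[(3S)-3-(tert-butyldimethylsilyloxy)-2,6,6-trimethylcyclohex-1-en-1-yl]-7-methylnona-2,6-dien-1-yl}furan-2(5H)-one
Conditions: second-generation Grubbs catalyst (5 mol%), CH2Cl2 (2 mM), 40 °C
Reagents that add atoms: none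
Why: Ring-closing metathesis joins the acrylate to the 1,1-disubstituted alkene, the most accessible alkene pair, to close the five-membered butenolide, while the tri- and tetrasubstituted alkenes are too hindered to compete.

Step 14
Reactants: 19 (5S)-4-[(tert-butyldimethylsilyloxy)methyl]-5-{(2Z,6E)-3-[(tert-butyldimethylsilyloxy)methyl]-9-[(3S)-3-(tert-butyldimethylsilyloxy)-2,6,6-trimethylcyclohex-1-en-1-yl]-7-methylnona-2,6-dien-1-yl}furan-2(5H)-one
Product: 20 (5S)-4-(hydroxymethyl)-5-{(2Z,6E)-3-(hydroxymethyl)-9-[(3S)-3-hydroxy-2,6,6-trimethylcyclohex-1-en-1-yl]-7-methylnona-2,6-dien-1-yl}furan-2(5H)-one (CNP0330392.1)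
Conditions: HF·pyridine, pyridine, THF, 0 °C → rt
Reagents that add atoms: none
Why: Buffered fluoride cleavage of the three silyl ethers (global desilylation) spares the butenolide, the alkenes and the allylic alcohols and touches no stereocentre.

## Compound list

1 | dihydro-β-ionone, 4-(2,6,6-trimethylcyclohex-1-en-1-yl)butan-2-one | CC1=C(CCC(C)=O)C(C)(C)CCC1 | starting material
2 | (1S)-2,4,4-trimethyl-3-(3-oxobutyl)cyclohex-2-en-1-yl 4-nitrobenzoate | CC1=C(CCC(C)=O)C(C)(C)CC[C@@H]1OC(=O)c1ccc(cc1)[N+](=O)[O-] | intermediate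
3 | 4-[(3S)-3-hydroxy-2,6,6-trimethylcyclohex-1-en-1-yl]butan-2-one | CC1=C(CCC(C)=O)C(C)(C)CC[C@@H]1O | intermediate
4 | 4-[(3S)-3-(tert-butyldimethylsilyloxy)-2,6,6-trimethylcyclohex-1-en-1-yl]butan-2-one | CC1=C(CCC(C)=O)C(C)(C)CC[C@@H]1O[Si](C)(C)C(C)(C)C | intermediate
5 | diethyl 4-[(3S)-3-(tert-butyldimethylsilyloxy)-2,6,6-trimethylcyclohex-1-en-1-yl]but-1-en-2-yl phosphate | CC1=C(CCC(=C)OP(=O)(OCC)OCC)C(C)(C)CC[C@@H]1O[Si](C)(C)C(C)(C)C | intermediate
6 | tert-butyl{[(1S)-3-(but-3-yn-1-yl)-2,4,4-trimethylcyclohex-2-en-1-yl]oxy}dimethylsilane | CC1=C(CCC#C)C(C)(C)CC[C@@H]1O[Si](C)(C)C(C)(C)C | intermediate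
7 | but-3-ene-1,2-diol (racemic) | C=CC(O)CO | starting material
8 | 1-(tert-butyldimethylsilyloxy)but-3-en-2-ol (racemic) | C=CC(O)CO[Si](C)(C)C(C)(C)C | intermediate
9 | 1-(tert-butyldimethylsilyloxy)but-3-en-2-one | C=CC(=O)CO[Si](C)(C)C(C)(C)C | intermediate
10 | (5E)-1-(tert-butyldimethylsilyloxy)-8-[(3S)-3-(tert-butyldimethylsilyloxy)-2,6,6-trimethylcyclohex-1-en-1-yl]-6-methyloct-5-en-2-one | CC1=C(CC/C(C)=C/CCC(=O)CO[Si](C)(C)C(C)(C)C)C(C)(C)CC[C@@H]1O[Si](C)(C)C(C)(C)C | intermediate
11 | 5-bromo-2-methylpent-2-ene | CC(C)=CCCBr | starting material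
12 | (2E)-5-bromo-2-methylpent-2-en-1-ol | OC/C(C)=C/CCBr | intermediate
13 | [(2S,3S)-3-(2-bromoethyl)-2-methyloxiran-2-yl]methanol | OC[C@]1(C)O[C@H]1CCBr | intermediate
14 | tert-butyl{[(2S,3S)-3-(2-bromoethyl)-2-methyloxiran-2-yl]methoxy}dimethylsilane | CC(C)(C)[Si](C)(C)OC[C@]1(C)O[C@H]1CCBr | intermediate
15 | (3S)-5-bromo-2-[(tert-butyldimethylsilyloxy)methyl]pent-1-en-3-ol | BrCC[C@H](O)C(=C)CO[Si](C)(C)C(C)(C)C | intermediate
16 | {(3S)-4-[(tert-butyldimethylsilyloxy)methyl]-3-hydroxypent-4-en-1-yl}triphenylphosphonium bromide | c1ccccc1[P+](c1ccccc1)(c1ccccc1)CC[C@H](O)C(=C)CO[Si](C)(C)C(C)(C)C.[Br-] | intermediate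
17 | (3S,5Z,9E)-2,6-bis[(tert-butyldimethylsilyloxy)methyl]-12-[(3S)-3-(tert-butyldimethylsilyloxy)-2,6,6-trimethylcyclohex-1-en-1-yl]-10-methyldodeca-1,5,9-trien-3-ol (present in the flask as its potassium alkoxide) | CC1=C(CC/C(C)=C/CC/C(=C/C[C@H](O)C(=C)CO[Si](C)(C)C(C)(C)C)CO[Si](C)(C)C(C)(C)C)C(C)(C)CC[C@@H]1O[Si](C)(C)C(C)(C)C | intermediate
18 | (3S,5Z,9E)-2,6-bis[(tert-butyldimethylsilyloxy)methyl]-12-[(3S)-3-(tert-butyldimethylsilyloxy)-2,6,6-trimethylcyclohex-1-en-1-yl]-10-methyldodeca-1,5,9-trien-3-yl prop-2-enoate | CC1=C(CC/C(C)=C/CC/C(=C/C[C@H](OC(=O)C=C)C(=C)CO[Si](C)(C)C(C)(C)C)CO[Si](C)(C)C(C)(C)C)C(C)(C)CC[C@@H]1O[Si](C)(C)C(C)(C)C | intermediate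
19 | (5S)-4-[(tert-butyldimethylsilyloxy)methyl]-5-{(2Z,6E)-3-[(tert-butyldimethylsilyloxy)methyl]-9-[(3S)-3-(tert-butyldimethylsilyloxy)-2,6,6-trimethylcyclohex-1-en-1-yl]-7-methylnona-2,6-dien-1-yl}furan-2(5H)-one | CC1=C(CC/C(C)=C/CC/C(=C/C[C@@H]2OC(=O)C=C2CO[Si](C)(C)C(C)(C)C)CO[Si](C)(C)C(C)(C)C)C(C)(C)CC[C@@H]1O[Si](C)(C)C(C)(C)C | intermediate
20 | (5S)-4-(hydroxymethyl)-5-{(2Z,6E)-3-(hydroxymethyl)-9-[(3S)-3-hydroxy-2,6,6-trimethylcyclohex-1-en-1-yl]-7-methylnona-2,6-dien-1-yl}furan-2(5H)-one | CC1=C(CC/C(C)=C/CC/C(=C/C[C@@H]2OC(=O)C=C2CO)CO)C(C)(C)CC[C@@H]1O | target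

## Step count and risks

Total step count: 14. Longest linear sequence: 8 steps (11 → 20 through steps 7 to 14); the ring branch from 1 is 7 steps.

The three steps most likely to fail:

Step 1 (the new C–H oxygenation). Site selectivity among the three allylic positions of the tetrasubstituted alkene and the level of enantioselectivity are unproven. The fallback uses known chemistry, sets out from 1 and comes back at 4. Compound 1 is protected with ethylene glycol (PPTS, benzene, reflux) as the dioxolane ketal of dihydro-β-ionone F1. Allylic oxidation with CrO3/3,5-dimethylpyrazole (CH2Cl2, −20 °C) gives the ring enone ketal F2. Corey–Bakshi–Shibata reduction with the (R)-methyl oxazaborolidine and BH3·SMe2 gives the (S)-allylic alcohol ketal F3, the alkenyl side acting as the large group. TBSCl and imidazole give the silyl ether ketal F4, and PPTS in wet acetone removes the dioxolane to give 4.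

Step 6 (conjugate addition of the alkenylalane). The vinyl ketone 9 polymerises easily and methyl transfer from aluminium can compete. The fallback sets out from 6 and comes back at 10. The same carboalumination (Me3Al, Cp2ZrCl2) is followed by n-BuLi and ethylene oxide, which opens the epoxide with the alkenyl ate complex and gives the (E)-homoallylic alcohol F5. I2, PPh3 and imidazole give the homoallylic iodide F6. Lithium–iodine exchange (t-BuLi, Et2O, −78 °C) and acylation with N-methoxy-N-methyl-2-(tert-butyldimethylsilyloxy)acetamide give 10.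

Step 10 (epoxide to allylic alcohol). Hydrogen abstraction could occur at the CH2OTBS group instead of the methyl group, or simple deoxygenation could compete. The fallback sets out from 13 and comes back at 15. I2, PPh3 and imidazole convert 13 into the epoxy iodide F7. Zn in refluxing ethanol opens it reductively to the isopropenyl carbinol F8 with the carbinol centre retained. SeO2 with t-BuOOH oxidises the allylic methyl group to give the 2-methylene-1,3-diol F9. TBSCl and imidazole at −20 °C silylate the primary hydroxyl selectively to give 15.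

Further compounds
F1 | step 1 | 2-methyl-2-[2-(2,6,6-trimethylcyclohex-1-en-1-yl)ethyl]-1,3-dioxolane | CC1=C(CCC2(C)OCCO2)C(C)(C)CCC1
F2 | step 1 | 2,4,4-trimethyl-3-[2-(2-methyl-1,3-dioxolan-2-yl)ethyl]cyclohex-2-en-1-one | CC1=C(CCC2(C)OCCO2)C(C)(C)CCC1=O
F3 | step 1 | (1S)-2,4,4-trimethyl-3-[2-(2-methyl-1,3-dioxolan-2-yl)ethyl]cyclohex-2-en-1-ol | CC1=C(CCC2(C)OCCO2)C(C)(C)CC[C@@H]1O
F4 | step 1 | tert-butyl({(1S)-2,4,4-trimethyl-3-[2-(2-methyl-1,3-dioxolan-2-yl)ethyl]cyclohex-2-en-1-yl}oxy)dimethylsilane | CC1=C(CCC2(C)OCCO2)C(C)(C)CC[C@@H]1O[Si](C)(C)C(C)(C)C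
F5 | step 6 | (3E)-6-[(3S)-3-(tert-butyldimethylsilyloxy)-2,6,6-trimethylcyclohex-1-en-1-yl]-4-methylhex-3-en-1-ol | CC1=C(CC/C(C)=C/CCO)C(C)(C)CC[C@@H]1O[Si](C)(C)C(C)(C)C
F6 | step 6 | tert-butyl({(1S)-3-[(3E)-6-iodo-3-methylhex-3-en-1-yl]-2,4,4-trimethylcyclohex-2-en-1-yl}oxy)dimethylsilane | CC1=C(CC/C(C)=C/CCI)C(C)(C)CC[C@@H]1O[Si](C)(C)C(C)(C)C
F7 | step 10 | (2R,3S)-3-(2-bromoethyl)-2-(iodomethyl)-2-methyloxirane | IC[C@]1(C)O[C@H]1CCBr
F8 | step 10 | (3S)-5-bromo-2-methylpent-1-en-3-ol | BrCC[C@H](O)C(C)=C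
F9 | step 10 | (3S)-5-bromo-2-methylidenepentane-1,3-diol | BrCC[C@H](O)C(=C)CO
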